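**Retrosynthetic overview**

1. The C2–O aryl ether is cut last: hydroquinone adds to C2 of a 2-(methylsulfonyl)chromone and expels methanesulfinate. A MOM group on O5 is the only protecting group.
2. The pyranone ring (O1, C2, C3, C4, C4a, C8a) is cut at C2: carbon disulfide supplies C2 and the acetyl group of an o-hydroxyacetophenone supplies C3 and C4. Blocking O5 forces closure through the phenol next to the prenyl group.
3. Ring A is cut at C4a–C5: the acetophenone is the intramolecular Claisen product of open-chain methyl (2E)-3-methoxy-4-prenyl-5,7-dioxooct-2-enoate. The strategy rests on ring A being an acylphloroglucinol: acyl-bearing C4a lies between oxygenated C5 and C8a, the O7 methyl maps onto a β-methoxyacrylate carbon, and the C8 prenyl group maps onto the chain carbon between that enol ether and a ketone.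
4. The chain is assembled from methyl (E)-3-methoxybut-2-enoate by γ-prenylation, γ-acetylation and acetylation of the resulting ketone dianion.
5. Ring order: ring A (carbocycle) first, then the pyranone ring; the hydroquinone ring is bought.

Key step: step 4

Remark: the target has no stereocenter and its only alkene is the symmetrically substituted prenyl double bond. The chain C4 centre of the open-chain intermediates is racemic and becomes an aromatic carbon in step 4. Ring atoms carry chromone locants (O1 to C8a); atoms of the octenoate are called chain C1 to chain C8.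

**Step 1**
Reactants: 1 methyl (2E)-3-methoxybut-2-enoate; 2 1-bromo-3-methylbut-2-ene (prenyl bromide)
Product: 4 methyl (2E)-3-methoxy-7-methylocta-2,6-dienoate, via lithium 1,3-dimethoxybuta-1,3-dien-1-olate 3 (not isolated)
Conditions: 1 (1.15 equiv), LiN(i-Pr)2 (1.1 equiv), THF, −78 °C; then 2 (1.0 equiv), DMPU, −78 to −20 °C
Reagents that add atoms: none
Why: Kinetic deprotonation of the methyl group that lies cis to the ester gives the chelated s-cis dienolate 3, and SN2 alkylation of such β-alkoxy dienolates with an allylic bromide (vinylogous enolate alkylation) should occur at the γ-carbon and return the (2E) β-methoxyacrylate, the slight excess of dienolate limiting double alkylation.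

**Step 2**
Reactants: 4 methyl (2E)-3-methoxy-7-methylocta-2,6-dienoate; 5 N-methoxy-N-methylacetamide
Product: 7 methyl (2E)-4-acetyl-3-methoxy-7-methylocta-2,6-dienoate (racemic at C4), via lithium 1,3-dimethoxy-7-methylocta-1,3,6-trien-1-olate 6 (not isolated)
Conditions: LiN(i-Pr)2 (1.1 equiv), THF, −78 °C; then 5 (1.2 equiv), −78 to −40 °C; AcOH quench at −78 °C
Reagents that add atoms: none
Why: The γ-dienolate 6 should be acylated at chain C4 in a Weinreb ketone synthesis (the γ-selectivity follows the γ-aldol behaviour of 3-methoxycrotonate dienolates), and the lithium-chelated hemiaminal persists until the cold acid quench, so the more acidic product never meets base and is not acylated twice.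

**Step 3**
Reactants: 7 methyl (2E)-4-acetyl-3-methoxy-7-methylocta-2,6-dienoate; 5 N-methoxy-N-methylacetamide
Product: 9 methyl (2E)-3-methoxy-4-(3-methylbut-2-en-1-yl)-5,7-dioxooct-2-enoate (racemic at C4), via dilithium bis-enolate 8 (not isolated)
Conditions: LiN(i-Pr)2 (2.3 equiv), THF, −78 to −40 °C; then 5 (1.2 equiv), −78 to −30 °C; AcOH quench at −78 °C
Reagents that add atoms: none
Why: The first equivalent of base removes the doubly activated chain C4–H and the second the acetyl CH3, and the dianion should be acylated at its terminal, more basic carbon (dianion acylation of a β-dicarbonyl-type system, Weinreb ketone synthesis), while low temperature and the cold acid quench keep the chain C5 enolate oxygen from lactonising onto the ester.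

**Step 4**
Reactants: 9 methyl (2E)-3-methoxy-4-(3-methylbut-2-en-1-yl)-5,7-dioxooct-2-enoate
Product: 11 1-[2,6-dihydroxy-4-methoxy-3-(3-methylbut-2-en-1-yl)phenyl]ethan-1-one, via 2-acetyl-5-methoxy-6-(3-methylbut-2-en-1-yl)cyclohex-4-ene-1,3-dione 10 (not isolated)
Conditions: Mg(OMe)2 (4 equiv), MeOH, 25 °C then reflux; work-up with cold 1 M HCl
Reagents that add atoms: none
Why: Mg(OMe)2 deprotonates the chain C5–C7 β-diketone to a magnesium-chelated diketonate whose central carbon, chain C6 (ring C4a), adds to the ester carbonyl, chain C1 (ring C5), in an intramolecular Claisen (Dieckmann-type) condensation; methoxide leaves to give trione 10, and two enolisations aromatise it to the phenoxide, which makes the closure irreversible and erases the racemic C4 centre. The closest known reaction type is the Mg(OMe)2-mediated Claisen cyclisation of 3,5,7-triketo esters and of their 2-pyrone forms to acylphloroglucinols, applied here to a 3-O-methyl enol ether with an alkyl group on chain C4. Ring A closes 6-exo-trig and no stereocenter is formed. The selectivity needed is C-acylation at chain C6 over O-acylation by the chain C5 enol oxygen (a 4-methoxy-2-pyrone) and over an aldol closure: the pyrone is a reactive enol lactone that methoxide should reopen to 9, and the carbon next to the ester is a vinylic CH of the β-methoxyacrylate that becomes nucleophilic only if chain C4 is deprotonated on top of the diketonate, which is disfavoured. The (2E) geometry holds the ester and chain C4 cis across C2=C3 as the closure requires, and any (2Z) isomer carried in from steps 2 and 3 can equilibrate by reversible methoxide addition–elimination at chain C3 under the same conditions.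

**Step 5**
Reactants: 11 1-[2,6-dihydroxy-4-methoxy-3-(3-methylbut-2-en-1-yl)phenyl]ethan-1-one
Product: 12 1-[2-hydroxy-4-methoxy-6-(methoxymethoxy)-3-(3-methylbut-2-en-1-yl)phenyl]ethan-1-one
Conditions: MOMCl (1.05 equiv), i-Pr2NEt (1.5 equiv), CH2Cl2, −10 to 0 °C
Reagents that add atoms: chloromethyl methyl ether (MOMCl), COCCl
Why: MOM ether formation (Williamson-type O-alkylation) with one equivalent of reagent should go to the phenol flanked by the ring hydrogen (the future O5), because the other hydroxyl is shielded by the prenyl group and held in the stronger, buttressed hydrogen bond to the acetyl oxygen, and a second alkylation of that chelated phenol is slow.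

**Step 6**
Reactants: 12 1-[2-hydroxy-4-methoxy-6-(methoxymethoxy)-3-(3-methylbut-2-en-1-yl)phenyl]ethan-1-one; 13 carbon disulfide
Product: 14 4-hydroxy-7-methoxy-5-(methoxymethoxy)-8-(3-methylbut-2-en-1-yl)-2H-chromene-2-thione
Conditions: KOtBu (3.5 equiv), 13 (3 equiv), THF, 0 to 25 °C; then cold 1 M HCl to pH 3–4
Reagents that add atoms: none
Why: The acetophenone enolate adds to CS2 to give a β-keto dithioate, and on acidification the only free phenol (O1, next to the prenyl group) closes onto the thiocarbonyl carbon with loss of H2S, which is the standard carbon disulfide annulation of o-hydroxyacetophenones to 4-hydroxychromene-2-thiones and fixes the prenyl group at C8.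

**Step 7**
Reactants: 14 4-hydroxy-7-methoxy-5-(methoxymethoxy)-8-(3-methylbut-2-en-1-yl)-2H-chromene-2-thione
Product: 15 7-methoxy-5-(methoxymethoxy)-8-(3-methylbut-2-en-1-yl)-2-(methylsulfanyl)-4H-chromen-4-one
Conditions: MeI (1.2 equiv), K2CO3 (1.5 equiv), acetone, 25 °C
Reagents that add atoms: iodomethane (MeI), CI
Why: The soft sulfur of the potassium salt of 14 should be alkylated by iodomethane (S-methylation, SN2) in preference to the 4-oxygen, which delivers the 2-(methylsulfanyl)chromone tautomer.

**Step 8**
Reactants: 15 7-methoxy-5-(methoxymethoxy)-8-(3-methylbut-2-en-1-yl)-2-(methylsulfanyl)-4H-chromen-4-one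
Product: 16 2-(methanesulfonyl)-7-methoxy-5-(methoxymethoxy)-8-(3-methylbut-2-en-1-yl)-4H-chromen-4-one
Conditions: 30% aq H2O2 (5 equiv), (NH4)6Mo7O24·4H2O (10 mol %), EtOH–THF, 0 to 25 °C
Reagents that add atoms: hydrogen peroxide, OO
Why: Molybdate-catalysed hydrogen peroxide oxidation of a sulfide to the sulfone is the method used for electron-poor heteroaryl sulfides that carry trisubstituted alkenes (as in the preparation of Julia–Kocienski sulfones), so the sulfur should be oxidised while the prenyl double bond, which a peracid would put at risk, and the MOM ether are left alone.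

**Step 9**
Reactants: 16 2-(methanesulfonyl)-7-methoxy-5-(methoxymethoxy)-8-(3-methylbut-2-en-1-yl)-4H-chromen-4-one; 17 hydroquinone (benzene-1,4-diol)
Product: 18 2-(4-hydroxyphenoxy)-7-methoxy-5-(methoxymethoxy)-8-(3-methylbut-2-en-1-yl)-4H-chromen-4-one
Conditions: 17 (5 equiv), K2CO3 (2 equiv), DMF, 25 °C, argon
Reagents that add atoms: none
Why: C2 of the sulfonylchromone is a vinylogous sulfonyl ester carbon, so the hydroquinone monoanion should add and methanesulfinate leave (addition–elimination at C2 of a chromone, SNAr-like), the fivefold excess of hydroquinone under argon suppressing double arylation and quinone formation.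

**Step 10**
Reactants: 18 2-(4-hydroxyphenoxy)-7-methoxy-5-(methoxymethoxy)-8-(3-methylbut-2-en-1-yl)-4H-chromen-4-one
Product: 19 7-O-methylepimedonin G, 5-hydroxy-2-(4-hydroxyphenoxy)-7-methoxy-8-(3-methylbut-2-en-1-yl)-4H-chromen-4-one
Conditions: 2 M HCl (aq), THF, 40 °C
Reagents that add atoms: none
Why: Acid-catalysed acetal hydrolysis should remove the MOM group, which is especially labile peri to the C4 carbonyl because the freed O5–H becomes chelated, while the prenyl group has no free ortho phenol with which to cyclise to a chroman (C7 bears OMe, C8a the ring oxygen) and aqueous THF avoids alcohol exchange at the C2 aryl ether.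

**Compound list**

1 | methyl (2E)-3-methoxybut-2-enoate | COC(=O)/C=C(/OC)C | starting material
2 | 1-bromo-3-methylbut-2-ene (prenyl bromide) | CC(C)=CCBr | starting material
3 | lithium 1,3-dimethoxybuta-1,3-dien-1-olate (dienolate of 1, enolate geometry not defined, formed in the flask) | C=C(OC)C=C(OC)[O-].[Li+] | intermediate
4 | methyl (2E)-3-methoxy-7-methylocta-2,6-dienoate | COC(=O)/C=C(/OC)CCC=C(C)C | intermediate
5 | N-methoxy-N-methylacetamide | CON(C)C(C)=O | starting material
6 | lithium 1,3-dimethoxy-7-methylocta-1,3,6-trien-1-olate (dienolate of 4, geometry not defined, formed in the flask) | CC(C)=CCC=C(OC)C=C(OC)[O-].[Li+] | intermediate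
7 | methyl (2E)-4-acetyl-3-methoxy-7-methylocta-2,6-dienoate (racemic at C4) | COC(=O)/C=C(/OC)C(CC=C(C)C)C(C)=O | intermediate
8 | dilithium 1,3-dimethoxy-4-(3-methylbut-2-en-1-yl)hexa-1,3,5-triene-1,5-bis(olate) (dianion of 7, geometry not defined, formed in the flask) | [Li+].[Li+].COC([O-])=CC(OC)=C(CC=C(C)C)C(=C)[O-] | intermediate
9 | methyl (2E)-3-methoxy-4-(3-methylbut-2-en-1-yl)-5,7-dioxooct-2-enoate (racemic at C4; largely the enol of the β-diketone) | COC(=O)/C=C(/OC)C(CC=C(C)C)C(=O)CC(C)=O | intermediate
10 | 2-acetyl-5-methoxy-6-(3-methylbut-2-en-1-yl)cyclohex-4-ene-1,3-dione (mixture of stereoisomers and tautomers, formed in the flask) | CC(=O)C1C(=O)C=C(OC)C(CC=C(C)C)C1=O | intermediate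
11 | 1-[2,6-dihydroxy-4-methoxy-3-(3-methylbut-2-en-1-yl)phenyl]ethan-1-one | CC(=O)c1c(O)cc(OC)c(CC=C(C)C)c1O | intermediate
12 | 1-[2-hydroxy-4-methoxy-6-(methoxymethoxy)-3-(3-methylbut-2-en-1-yl)phenyl]ethan-1-one | CC(=O)c1c(OCOC)cc(OC)c(CC=C(C)C)c1O | intermediate
13 | carbon disulfide | S=C=S | starting material
14 | 4-hydroxy-7-methoxy-5-(methoxymethoxy)-8-(3-methylbut-2-en-1-yl)-2H-chromene-2-thione | S=C1C=C(O)c2c(OCOC)cc(OC)c(CC=C(C)C)c2O1 | intermediate
15 | 7-methoxy-5-(methoxymethoxy)-8-(3-methylbut-2-en-1-yl)-2-(methylsulfanyl)-4H-chromen-4-one | CSc1cc(=O)c2c(OCOC)cc(OC)c(CC=C(C)C)c2o1 | intermediate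
16 | 2-(methanesulfonyl)-7-methoxy-5-(methoxymethoxy)-8-(3-methylbut-2-en-1-yl)-4H-chromen-4-one | CS(=O)(=O)c1cc(=O)c2c(OCOC)cc(OC)c(CC=C(C)C)c2o1 | intermediate
17 | hydroquinone (benzene-1,4-diol) | Oc1ccc(O)cc1 | starting material
18 | 2-(4-hydroxyphenoxy)-7-methoxy-5-(methoxymethoxy)-8-(3-methylbut-2-en-1-yl)-4H-chromen-4-one | COCOc1cc(OC)c(CC=C(C)C)c2oc(Oc3ccc(O)cc3)cc(=O)c12 | intermediate
19 | 7-O-methylepimedonin G, 5-hydroxy-2-(4-hydroxyphenoxy)-7-methoxy-8-(3-methylbut-2-en-1-yl)-4H-chromen-4-one | COc1cc(O)c2c(=O)cc(Oc3ccc(O)cc3)oc2c1CC=C(C)C | target

**Step count and risks**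

Total step count: 10. Longest linear sequence: 10 steps (1 to 19); compounds 2, 5, 13 and 17 are purchased and enter directly.

Steps most likely to fail:

Step 4 (Claisen closure of ring A). C-acylation by the diketonate may be too slow at the deactivated β-methoxyacrylate ester. Lactonisation to the 2-pyrone, retro-Claisen loss of the terminal acetyl group by methoxide, or closure through a chain C4 dienolate could then drain the material. Fallback: ring A is taken from an aromatic feedstock instead of being folded. The fallback sets out from prenyl bromide 2, which would C-prenylate purchased 1-(2,6-dihydroxy-4-methoxyphenyl)ethan-1-one (CC(=O)c1c(O)cc(OC)cc1O) in cold aqueous KOH, a direct C-alkylation of a phloroglucinol-type phenoxide. The two open ring positions of that ketone are equivalent, so only O-prenylated and doubly prenylated material would have to be separated. The fallback comes back to the route at 11.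

Step 3 (acetylation of the ketone dianion). The second deprotonation may be incomplete, the dianion may be quenched by proton transfer from the amide, or the chain C5 enolate oxygen may lactonise onto the ester on warming. Fallback: all four carbons are brought in by one acylation, with the far ketone masked. The fallback sets out from 4. Dienolate 6, made as in step 2, would be acylated with N-methoxy-N-methyl-2-(2-methyl-1,3-dioxolan-2-yl)acetamide F1. F1 is prepared from purchased ethyl 2-(2-methyl-1,3-dioxolan-2-yl)acetate (CCOC(=O)CC1(C)OCCO1) with MeNH(OMe)·HCl and i-PrMgCl in THF. The acylation should give methyl (2E)-3-methoxy-7-methyl-4-[(2-methyl-1,3-dioxolan-2-yl)acetyl]octa-2,6-dienoate F2. Mild hydrolysis of the dioxolane (pyridinium p-toluenesulfonate, wet acetone) would release the β-diketone, and the fallback comes back to the route at 9.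

Step 5 (differentiation of the two phenols). Discrimination between the two hydroxyl groups may be poor, or double alkylation may occur, so that the wrong oxygen would later close the pyranone ring. Fallback: selection by cleavage rate instead of by protection rate. The fallback sets out from 11, which would be protected at both oxygens (MOMCl in excess, NaH, DMF) to give 1-[4-methoxy-2,6-bis(methoxymethoxy)-3-(3-methylbut-2-en-1-yl)phenyl]ethan-1-one F3. One acetal would then be removed with catalytic HCl in MeOH at 0 °C. The MOM group wedged between the acetyl and prenyl groups should go first, through relief of strain and formation of the buttressed hydrogen bond, and that new hydrogen bond should slow cleavage of the second acetal. The fallback comes back to the route at 12.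

**Further compounds**

F0 | step 4 | none | none
F1 | step 3 | N-methoxy-N-methyl-2-(2-methyl-1,3-dioxolan-2-yl)acetamide | CON(C)C(=O)CC1(C)OCCO1
F2 | step 3 | methyl (2E)-3-methoxy-7-methyl-4-[(2-methyl-1,3-dioxolan-2-yl)acetyl]octa-2,6-dienoate | COC(=O)/C=C(/OC)C(CC=C(C)C)C(=O)CC1(C)OCCO1
F3 | step 5 | 1-[4-methoxy-2,6-bis(methoxymethoxy)-3-(3-methylbut-2-en-1-yl)phenyl]ethan-1-one | CC(=O)c1c(OCOC)cc(OC)c(CC=C(C)C)c1OCOC
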